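All constants come from no measurement.

Product is what you want, and a ledger of the limiting reagent shows how much of it each set-up can book in the time you give it.

| setting | autumn | dusk | midnight | dawn |
|---|---|---|---|---|
| substrate | 0.020 M | 0.020 M | 0.020 M | 0.020 M (fed, over 12.5 h) |
| partner | 0.0400 M | 0.0400 M | 0.0400 M (fed, over 12.5 h) | 0.0400 M |
| precatalyst | 40 µM | 40 µM | 40 µM | 40 µM |
| time | 25 h |  | 25 h | 25 h |
| remark | a closed flask charged with all of it at once and left for 25 h | a single well-mixed tank run continuously and read at steady state, 25 h in it on average | all but partner at the start; partner goes in evenly over 12.5 h, the run ends at 25 h | a stirred flask in which substrate is dosed at a steady rate over 12.5 h without added volume, worked up at 25 h |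

    substrate + partner + catalyst → product + catalyst, rate k1*[substrate]*[partner]*[catalyst]/(1 + ([substrate]/sat1)) (sat1 = 50.0 mM, k1 = 4510 M⁻² min⁻¹)
    catalyst + product ⇌ idle complex (K2 = 36 M⁻¹, k2 = 0.263 M⁻¹ min⁻¹)
    partner + precatalyst → catalyst + spent reagent (k3 = 1.04 M⁻¹ min⁻¹)

- amounts and yields of product count idle complex too
- the stated concentrations are those of everything mixed, before any reaction; amounts are the same in each set-up
- the feed brings no volume worth counting
- run time (autumn): 25 h

* the set-up with the highest amount of product at the outlet or at the end, in percent of the substrate put in ("none" if the first two lie within 2 percentage points) (autumn / dusk / midnight / dawn / none)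
* amount of product at the outlet or at the end, in percent of the substrate put in, autumn
* amount of product at the outlet or at the end, in percent of the substrate put in, dusk
* amount of product at the outlet or at the end, in percent of the substrate put in, midnight
* amount of product at the outlet or at the end, in percent of the substrate put in, dawn

Substrate is the limiting reagent: 0.020 M stands against 0.0400 M of partner, and each mole of product takes one of each. Now close the books on autumn. Each mole of substrate is entered as product, and the partner pays for it. Partner also pays 40 µM to turn precatalyst into catalyst, a job of about 24.0 min, which leaves 0.0200 M. Idle complex holds at most 40 µM of the product, and that still counts as product. The catalyst, though, is then free for a share of 58.1%.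

With the substrate entry closed, the saturation term drops out of the rate law, and these entries give 0.126 h⁻¹: the closing constant, the pseudo-first-order rate constant of the limiting reagent once its ledger is closed.

Held constant, that rate integrates in closed form. My autumn figure is 95.7%, and the same constant in the tank's steady-state balance gives dusk 75.8%. The average dose arrives at 6.25 h, so I give each fed flask 18.8 h to run: midnight 90.5%, dawn 90.5%. Expect the autumn figure to read low: with the charged [substrate] and [partner], the precatalyst turned to catalyst and no idle complex, the same expression gives 0.309 h⁻¹. My pick is autumn.

The forecast, holding that “catalyst is soon fully available”, also picks autumn, with 98% for autumn, 79.4% for dusk, 95.1% for midnight and 94.8% for dawn. Those figures stand above mine.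

The simulation gives 98.1% for autumn, 79.4% for dusk, 95.1% for midnight and 94.9% for dawn, so autumn leads. Autumn ends with 1.93% of its substrate left. Start the closing constant from the 10.1% standing in autumn at 12.5 h and it carries that to 2.11% by the end.

In the neighbour of autumn charged with 0.010 M of partner, partner is the limiting reagent and, after its 40 µM paid for precatalyst, the ledger caps product at 49.8%. Its closing constant is 0.0663 h⁻¹, which gives 40.3%; the computed flask reaches 44.5%, with 11% of its partner left.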